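**Retrosynthetic overview**

1. Atom labels used throughout: C1 lactone C=O; C2 C(OH); C3 CH(OBu); oxane C5–O–C9 (C7 OH); C11 CHMe; diene C12–C15; oxolane C17–O–C20 (C18 Me, C19 CH2); C21 CHOH; C23 lactone CH–O; C24 CH(OBu).
2. The macrocycle is opened at C13–C14 (oxidative diyne coupling, then Z,Z-semireduction), at C21–C22 (chelation-controlled Mukaiyama aldol) and at C2–C3 (tartrate enolate aldol), giving an oxane aldehyde (C3–C13), L-tartrate acetonide (C1, C2, C23, C24) and an oxolane aldehyde (C14–C21).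
3. Key disconnection: the oxolane C19–C20 bond, by Petasis–Ferrier rearrangement of a 4-methylidene-1,3-dioxolane. The enabling feature is that in the 2,5-cis oxolane ring (O, C17, C18, C19, C20) the ring oxygen sits on C17 next to the methyl-bearing C18. With C18 stored as a ketone this is an α-oxy-carbonyl unit, so C17/C18 come from an α-hydroxy acid, C20 from an aldehyde, and the acetal tether turns C19–C20 into an enolate/oxocarbenium bond.
4. Stereochemical relay: C17 (bought) → C20 (key step) → C18 (hydrogenation) → C21 (chelation) → C23 (1,3-anti reduction); C24 (bought) → C2 (anti aldol) → C3 (CBS reduction); C11 (catalysis), C9 (allylation) → C5/C7 (Prins).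
5. Ring order: oxolane (step 4), oxane (step 13), γ-lactone (step 24), macrocycle (step 29); the end game is ketal removal, bis-butyrylation, alkyne unmasking, ring closure, semireduction, desilylation.

Key step: step 4

Assumption: the ligand antipodes written in steps 10 and 11 ((S)-DTBM-SEGPHOS, (S)-BINOL) are those expected to give the drawn configurations; should the sense of induction be the opposite, the mirror-image ligand is used.

**Oxolane fragment (C14–C21)**

Step 1
Reactants: 1 O-benzyl-D-serine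
Product: 2 (R)-3-(benzyloxy)-2-hydroxypropanoic acid
Conditions: NaNO2, H2SO4 (1 M aq.), 0 °C → rt
Reagents that add atoms: water, O
Why: Diazotisation of the α-amino acid with carboxylate participation (double inversion) should replace NH2 by OH with net retention, so C17 keeps the bought (R) configuration.

Step 2
Reactants: 2 (R)-3-(benzyloxy)-2-hydroxypropanoic acid; 3 (tert-butyldimethylsilyloxy)acetaldehyde
Product: 5 (2R,5R)-5-[(benzyloxy)methyl]-2-[(tert-butyldimethylsilyloxy)methyl]-1,3-dioxolan-4-one, via bis-TMS hydroxy acid 4 (not isolated)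
Conditions: TMSCl, Et3N, CH2Cl2, 0 °C → rt; then 3, TMSOTf (cat.), CH2Cl2, −78 °C
Reagents that add atoms: none
Why: Silyl-triflate-catalysed acetalisation of a bis-silylated α-hydroxy acid with an aldehyde should give the dioxolanone without epimerising C17; the cis isomer should predominate, but the acetal configuration is erased in step 4.

Step 3
Reactants: 5 dioxolanone
Product: 6 (2R,5R)-5-[(benzyloxy)methyl]-2-[(tert-butyldimethylsilyloxy)methyl]-4-methylidene-1,3-dioxolane
Conditions: Cp2TiMe2, toluene/THF, 65 °C, dark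
Reagents that add atoms: dimethyltitanocene, C[Ti](C)(C1C=CC=C1)C1C=CC=C1
Why: Petasis methylenation of the lactone-type carbonyl is non-basic, so C17 and both ethers should survive and the enol acetal should form cleanly.

Step 4
Reactants: 6 enol acetal
Product: 7 (2R,5R)-2-[(benzyloxy)methyl]-5-[(tert-butyldimethylsilyloxy)methyl]oxolan-3-one (2,5-cis)
Conditions: Me2AlCl, CH2Cl2, −78 → 0 °C
Reagents that add atoms: none
Why: Me2AlCl should ionise the enol acetal at the bond between C20 and the enol-ether oxygen, giving an aluminium enolate (C18–C19) and an O17=C20 oxocarbenium ion held together through the future ring oxygen, and the enolate carbon C19 then attacks C20 (Petasis–Ferrier rearrangement; closest precedent is the Lewis-acid rearrangement of 4-methylidene-1,3-dioxolanes to 3-oxygenated oxolanes). The oxolane closes in a formally 5-(enolendo)-endo-trig, aldol-type mode, which the cationic acceptor makes feasible and which is documented for the dioxolane series. C17 is not part of the enolate and keeps its configuration; the new centre C20 is set by substrate control, because the (E)-oxocarbenium closes through an envelope with the C17 and C20 substituents both pseudo-equatorial, giving the 2,5-cis ring from either acetal epimer of 6. The step needs ionisation at the enol-ether oxygen rather than at O17 or at the silyl and benzyl ethers, which the much more labile enol acetal should secure at −78 °C, and it needs the ketone to survive, for which non-reducing Me2AlCl is chosen. In one operation a temporary acetal made from two simple pieces becomes the C19–C20 bond, the ring, the C20 stereocentre and the C18 carbonyl that later delivers the C18 methyl group.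

Step 5
Reactants: 7 oxolan-3-one
Product: 8 (2S,5R)-2-[(benzyloxy)methyl]-5-[(tert-butyldimethylsilyloxy)methyl]-3-methylideneoxolane
Conditions: Cp2TiMe2, toluene, 65 °C, dark
Reagents that add atoms: dimethyltitanocene, C[Ti](C)(C1C=CC=C1)C1C=CC=C1
Why: Non-basic Petasis methylenation of the α-alkoxy ketone should avoid enolisation at C17 and ring-opening β-elimination while installing the future C18 methyl carbon.

Step 6
Reactants: 8 methylideneoxolane
Product: 9 [(2S,3R,5R)-5-[(tert-butyldimethylsilyloxy)methyl]-3-methyloxolan-2-yl]methanol (all-cis)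
Conditions: H2 (1 atm), Pd/C, EtOAc, rt
Reagents that add atoms: none
Why: Heterogeneous hydrogenation should deliver hydrogen to the alkene face opposite the two cis CH2OR groups on C17 and C20, placing the C18 methyl cis to both, and the same conditions hydrogenolyse the benzyl ether while the TBS ether stays.

Step 7
Reactants: 9 oxolanylmethanol; 10 (triisopropylsilyl)acetylene
Product: 13 tert-butyldimethyl{[(2R,4R,5R)-4-methyl-5-[3-(triisopropylsilyl)prop-2-yn-1-yl]oxolan-2-yl]methoxy}silane, via primary triflate 11 (not isolated), via lithium acetylide 12 (not isolated)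
Conditions: Tf2O, 2,6-lutidine, CH2Cl2, −78 °C; then 10, n-BuLi, THF/DMPU, −78 → −20 °C
Reagents that add atoms: none
Why: SN2 displacement of a primary triflate by a lithium acetylide is a standard way to attach the C14–C15 alkyne to C16; no stereocentre is touched.

Step 8
Reactants: 13 silyl ether
Product: 14 [(2R,4R,5R)-4-methyl-5-[3-(triisopropylsilyl)prop-2-yn-1-yl]oxolan-2-yl]methanol
Conditions: CSA (cat.), MeOH/CH2Cl2, 0 °C
Reagents that add atoms: none
Why: Acid-catalysed methanolysis removes the primary TBS ether, whereas the C-bound TIPS group is stable to acid.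

Step 9
Reactants: 14 alcohol
Product: 15 (2R,4R,5R)-4-methyl-5-[3-(triisopropylsilyl)prop-2-yn-1-yl]oxolane-2-carbaldehyde
Conditions: DMP, NaHCO3, CH2Cl2, 0 °C → rt
Reagents that add atoms: none
Why: Buffered Dess–Martin oxidation should give the α-alkoxy aldehyde (C21) without epimerising C20; it is used directly in step 23.

**Oxane fragment (C3–C13)**

Step 10
Reactants: 16 (E)-but-2-enal; 10 (triisopropylsilyl)acetylene
Product: 17 (R)-3-methyl-5-(triisopropylsilyl)pent-4-ynal
Conditions: [Rh(OAc)(C2H4)2]2 (cat.), (S)-DTBM-SEGPHOS, MeOH, 40 °C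
Reagents that add atoms: none
Why: Rhodium-catalysed asymmetric conjugate alkynylation of an enal with a bulky silylacetylene (the TIPS group suppresses alkyne dimerisation) should set C11 by catalyst control.

Step 11
Reactants: 17 alkynyl aldehyde
Product: 18 (4S,6R)-6-methyl-8-(triisopropylsilyl)oct-1-en-7-yn-4-ol
Conditions: (S)-BINOL (cat.), Ti(OiPr)4 (cat.), 4 Å MS, allylSnBu3, CH2Cl2, −20 °C
Reagents that add atoms: allyltributylstannane, C=CC[Sn](CCCC)(CCCC)CCCC
Why: Keck allylation should set C9 by reagent control of the aldehyde face, the remote C11 centre exerting little bias.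

Step 12
Reactants: 18 homoallylic alcohol
Product: 19 methyl (E)-3-{[(4S,6R)-6-methyl-8-(triisopropylsilyl)oct-1-en-7-yn-4-yl]oxy}prop-2-enoate
Conditions: methyl propiolate, N-methylmorpholine (cat.), CH2Cl2, rt
Reagents that add atoms: methyl propiolate, C#CC(=O)OC
Why: Amine-catalysed oxa-Michael addition of the alcohol to the propiolate should give the (E)-β-alkoxyacrylate needed for the Prins step.

Step 13
Reactants: 19 β-alkoxyacrylate
Product: 21 methyl 2-[(2R,4S,6R)-4-hydroxy-6-[(2R)-2-methyl-4-(triisopropylsilyl)but-3-yn-1-yl]oxan-2-yl]acetate, via C7 trifluoroacetate 20 (not isolated)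
Conditions: TFA, CH2Cl2, 0 °C → rt; then K2CO3, MeOH, 0 °C
Reagents that add atoms: trifluoroacetic acid, OC(=O)C(F)(F)F
Why: Protonation of the vinylogous carbonate gives an oxocarbenium ion that should undergo Prins cyclisation through a chair with the C5 and C9 substituents equatorial and equatorial trifluoroacetate capture at C7, so C5 and C7 are relayed from C9 (all-cis oxane); methanolysis then frees the C7 hydroxyl.

Step 14
Reactants: 21 hydroxy ester
Product: 22 methyl 2-[(2R,4S,6R)-4-(tert-butyldiphenylsilyloxy)-6-[(2R)-2-methyl-4-(triisopropylsilyl)but-3-yn-1-yl]oxan-2-yl]acetate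
Conditions: TBDPSCl, imidazole, DMF, rt
Reagents that add atoms: tert-butyl(chloro)diphenylsilane, CC(C)(C)[Si](Cl)(c1ccccc1)c1ccccc1
Why: Standard silylation installs an acid-robust ether on the equatorial C7 hydroxyl that must survive the ketal hydrolysis of step 26.

Step 15
Reactants: 22 ester
Product: 23 2-[(2R,4S,6R)-4-(tert-butyldiphenylsilyloxy)-6-[(2R)-2-methyl-4-(triisopropylsilyl)but-3-yn-1-yl]oxan-2-yl]acetaldehyde
Conditions: i-Bu2AlH, CH2Cl2, −78 °C
Reagents that add atoms: none
Why: Partial reduction of the methyl ester at −78 °C should stop at the C3 aldehyde through the stable aluminium hemiacetal.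

**Linking piece and fragment union**

Step 16
Reactants: 24 dimethyl (4R,5R)-2,2-dimethyl-1,3-dioxolane-4,5-dicarboxylate (L-tartrate acetonide); 23 oxane aldehyde
Product: 26 tartrate–oxane aldol adduct (C3 epimers), via lithium enolate 25 (not isolated)
Conditions: LDA, THF, −78 °C; then 23, −78 °C
Reagents that add atoms: none
Why: The aldol addition should occur on the enolate face anti to the C24 ester on the dioxolane, setting quaternary C2 with the C1 ester cis to C23, while the ketal ring holds the β C–O bond out of conjugation and suppresses β-elimination; C3 forms as a mixture that converges in steps 17–18.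

Step 17
Reactants: 26 aldol adduct
Product: 27 C3 ketone (β-keto ester)
Conditions: DMP, NaHCO3, CH2Cl2, rt
Reagents that add atoms: none
Why: Dess–Martin oxidation converges both C3 epimers to a β-keto ester that cannot enolise between the carbonyls because C2 is quaternary.

Step 18
Reactants: 27 β-keto ester
Product: 28 (3R)-alcohol
Conditions: (S)-Me-CBS, catecholborane, toluene, −78 °C
Reagents that add atoms: none
Why: Corey–Bakshi–Shibata reduction should distinguish the large quaternary C2 side from the small C4 methylene side and set C3 as (R) by reagent control.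

Step 19
Reactants: 28 (3R)-alcohol
Product: 29 C3 triethylsilyl ether
Conditions: TESOTf, 2,6-lutidine, CH2Cl2, −78 °C
Reagents that add atoms: triethylsilyl triflate, CC[Si](CC)(CC)OS(=O)(=O)C(F)(F)F
Why: Silylation of the hindered alcohol with the silyl triflate blocks retro-aldol cleavage in the basic steps that follow and is removed together with the ketal in step 26.

Step 20
Reactants: 29 diester
Product: 30 C23 Weinreb amide (C1 methyl ester kept)
Conditions: MeNHOMe·HCl, i-PrMgCl, THF, −20 °C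
Reagents that add atoms: N,O-dimethylhydroxylamine hydrochloride, CNOC.Cl
Why: The magnesium amide should attack only the accessible C23 ester, the C1 ester on the quaternary C2 being too hindered.

Step 21
Reactants: 30 Weinreb amide
Product: 31 C23 methyl ketone
Conditions: MeMgBr, THF, −78 → 0 °C
Reagents that add atoms: methylmagnesium bromide, C[Mg]Br
Why: Grignard addition to the Weinreb amide stops at the ketone through the chelated tetrahedral intermediate and brings in C22.

Step 22
Reactants: 31 methyl ketone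
Product: 32 C22–C23 trimethylsilyl enol ether
Conditions: LiHMDS, TMSCl, Et3N, THF, −78 °C
Reagents that add atoms: chlorotrimethylsilane, C[Si](C)(C)Cl
Why: Kinetic deprotonation at the methyl group with in situ silylation should give the less substituted enol silane; C24 is hindered and C2 has no hydrogen.

Step 23
Reactants: 32 enol silane; 15 oxolane aldehyde
Product: 33 β-hydroxy ketone (C21 OH, C23 C=O)
Conditions: MgBr2·OEt2, CH2Cl2, −78 → −40 °C; aqueous work-up
Reagents that add atoms: none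
Why: In this Mukaiyama aldol MgBr2 should chelate the aldehyde oxygen and the oxolane ring oxygen, so the enol silane attacks the face anti to C19 and sets C21 syn to the C20 oxygen.

Step 24
Reactants: 33 β-hydroxy ketone
Product: 35 γ-lactone cis-fused to the isopropylidene ketal (free C21 OH), via 21,23-anti diol 34 (not isolated)
Conditions: Me4NBH(OAc)3, MeCN/AcOH, −30 °C; then Et3N, DMAP (cat.), CH2Cl2, rt
Reagents that add atoms: none
Why: Evans–Saksena reduction delivers hydride intramolecularly from the C21-bound borohydride through a chair to give the 1,3-anti diol (sets C23), whose C23 hydroxyl then closes the γ-lactone onto the cis-disposed C1 ester (5-exo-trig).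

Step 25
Reactants: 35 lactone alcohol
Product: 36 C21 tert-butyldiphenylsilyl ether
Conditions: TBDPSCl, imidazole, DMAP (cat.), DMF, 40 °C
Reagents that add atoms: tert-butyl(chloro)diphenylsilane, CC(C)(C)[Si](Cl)(c1ccccc1)c1ccccc1
Why: Silylation protects the C21 hydroxyl with a group that survives aqueous acid and is removed only at the end.

**End game**

Step 26
Reactants: 36 fully protected seco compound
Product: 37 2,3,24-triol
Conditions: TFA/H2O (9:1), 0 °C → rt
Reagents that add atoms: none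
Why: Aqueous acid hydrolyses the isopropylidene ketal and the triethylsilyl ether, whereas the two TBDPS ethers, the C-silyl alkynes and the lactone should survive.

Step 27
Reactants: 37 triol
Product: 38 3,24-di-O-butanoate
Conditions: (n-PrCO)2O, DMAP, pyridine, CH2Cl2, 0 °C → rt
Reagents that add atoms: butanoic anhydride, CCCC(=O)OC(=O)CCC
Why: DMAP-catalysed acylation should esterify the two secondary hydroxyls (C3, C24) and leave the hindered tertiary C2 hydroxyl free.

Step 28
Reactants: 38 bis(silylalkyne)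
Product: 40 bis(terminal alkyne) seco compound, via disilver diacetylide 39 (not isolated)
Conditions: AgF, MeOH/THF, rt, dark; then HCl (1 M aq.), 0 °C
Reagents that add atoms: none
Why: Fluoride-assisted transfer of each alkynyl group from silicon to silver followed by protonolysis removes C-bound TIPS groups while TBDPS ethers and esters are tolerated.

Step 29
Reactants: 40 bis(terminal alkyne)
Product: 41 macrocyclic 12,14-diyne
Conditions: Cu(OAc)2, pyridine/Et2O, 50 °C, high dilution (slow addition)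
Reagents that add atoms: none
Why: Eglinton oxidative coupling of the two terminal alkynes at high dilution should close the macrocycle by forming C13–C14, the large ring accommodating the linear diyne.

Step 30
Reactants: 41 macrocyclic diyne
Product: 42 7,21-bis-O-TBDPS ether of the target (12Z,14Z)
Conditions: Zn(Cu/Ag), MeOH/H2O, rt → 40 °C
Reagents that add atoms: none
Why: Activated zinc in a protic medium reduces each triple bond of a conjugated diyne by cis addition and should stop at the (Z,Z)-diene, leaving esters and lactone untouched.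

Step 31
Reactants: 42 bis-silyl ether
Product: 43 target CNP0255197.1
Conditions: HF·pyridine, pyridine/THF, 0 °C → rt
Reagents that add atoms: none
Why: Buffered fluoride cleaves the two TBDPS ethers (C7, C21) under conditions that should not open the lactone, migrate the butanoates or isomerise the diene.

**Compound list**

1 | O-benzyl-D-serine, (R)-2-amino-3-(benzyloxy)propanoic acid | N[C@H](COCc1ccccc1)C(=O)O | starting material
2 | (R)-3-(benzyloxy)-2-hydroxypropanoic acid | O[C@H](COCc1ccccc1)C(=O)O | intermediate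
3 | (tert-butyldimethylsilyloxy)acetaldehyde | O=CCO[Si](C)(C)C(C)(C)C | starting material
4 | trimethylsilyl (R)-3-(benzyloxy)-2-(trimethylsilyloxy)propanoate | C[Si](C)(C)O[C@H](COCc1ccccc1)C(=O)O[Si](C)(C)C | intermediate
5 | (2R,5R)-5-[(benzyloxy)methyl]-2-[(tert-butyldimethylsilyloxy)methyl]-1,3-dioxolan-4-one (cis; the epimer at position 2 converges in step 4) | O1[C@H](COCc2ccccc2)C(=O)O[C@@H]1CO[Si](C)(C)C(C)(C)C | intermediate
6 | (2R,5R)-5-[(benzyloxy)methyl]-2-[(tert-butyldimethylsilyloxy)methyl]-4-methylidene-1,3-dioxolane | O1[C@H](COCc2ccccc2)C(=C)O[C@@H]1CO[Si](C)(C)C(C)(C)C | intermediate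
7 | (2R,5R)-2-[(benzyloxy)methyl]-5-[(tert-butyldimethylsilyloxy)methyl]oxolan-3-one (2,5-cis) | c1ccccc1COC[C@H]2O[C@H](CC2=O)CO[Si](C)(C)C(C)(C)C | intermediate
8 | (2S,5R)-2-[(benzyloxy)methyl]-5-[(tert-butyldimethylsilyloxy)methyl]-3-methylideneoxolane | c1ccccc1COC[C@H]2O[C@H](CC2=C)CO[Si](C)(C)C(C)(C)C | intermediate
9 | [(2S,3R,5R)-5-[(tert-butyldimethylsilyloxy)methyl]-3-methyloxolan-2-yl]methanol (all-cis) | OC[C@H]1O[C@H](C[C@H]1C)CO[Si](C)(C)C(C)(C)C | intermediate
10 | (triisopropylsilyl)acetylene | C#C[Si](C(C)C)(C(C)C)C(C)C | starting material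
11 | [(2S,3R,5R)-5-[(tert-butyldimethylsilyloxy)methyl]-3-methyloxolan-2-yl]methyl triflate | FC(F)(F)S(=O)(=O)OC[C@H]1O[C@H](C[C@H]1C)CO[Si](C)(C)C(C)(C)C | intermediate
12 | lithium (triisopropylsilyl)acetylide | [Li]C#C[Si](C(C)C)(C(C)C)C(C)C | intermediate
13 | tert-butyldimethyl{[(2R,4R,5R)-4-methyl-5-[3-(triisopropylsilyl)prop-2-yn-1-yl]oxolan-2-yl]methoxy}silane | CC(C)[Si](C#CC[C@H]1O[C@H](C[C@H]1C)CO[Si](C)(C)C(C)(C)C)(C(C)C)C(C)C | intermediate
14 | [(2R,4R,5R)-4-methyl-5-[3-(triisopropylsilyl)prop-2-yn-1-yl]oxolan-2-yl]methanol | CC(C)[Si](C#CC[C@H]1O[C@H](C[C@H]1C)CO)(C(C)C)C(C)C | intermediate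
15 | (2R,4R,5R)-4-methyl-5-[3-(triisopropylsilyl)prop-2-yn-1-yl]oxolane-2-carbaldehyde | CC(C)[Si](C#CC[C@H]1O[C@H](C[C@H]1C)C=O)(C(C)C)C(C)C | intermediate
16 | (E)-but-2-enal | C/C=C/C=O | starting material
17 | (R)-3-methyl-5-(triisopropylsilyl)pent-4-ynal | O=CC[C@@H](C)C#C[Si](C(C)C)(C(C)C)C(C)C | intermediate
18 | (4S,6R)-6-methyl-8-(triisopropylsilyl)oct-1-en-7-yn-4-ol | C=CC[C@@H](C[C@@H](C)C#C[Si](C(C)C)(C(C)C)C(C)C)O | intermediate
19 | methyl (E)-3-{[(4S,6R)-6-methyl-8-(triisopropylsilyl)oct-1-en-7-yn-4-yl]oxy}prop-2-enoate | C=CC[C@@H](C[C@@H](C)C#C[Si](C(C)C)(C(C)C)C(C)C)O/C=C/C(=O)OC | intermediate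
20 | methyl 2-[(2R,4S,6R)-6-[(2R)-2-methyl-4-(triisopropylsilyl)but-3-yn-1-yl]-4-(trifluoroacetoxy)oxan-2-yl]acetate | COC(=O)C[C@H]1C[C@@H](OC(=O)C(F)(F)F)C[C@@H](C[C@@H](C)C#C[Si](C(C)C)(C(C)C)C(C)C)O1 | intermediate
21 | methyl 2-[(2R,4S,6R)-4-hydroxy-6-[(2R)-2-methyl-4-(triisopropylsilyl)but-3-yn-1-yl]oxan-2-yl]acetate (all-cis oxane) | COC(=O)C[C@H]1C[C@@H](O)C[C@@H](C[C@@H](C)C#C[Si](C(C)C)(C(C)C)C(C)C)O1 | intermediate
22 | methyl 2-[(2R,4S,6R)-4-(tert-butyldiphenylsilyloxy)-6-[(2R)-2-methyl-4-(triisopropylsilyl)but-3-yn-1-yl]oxan-2-yl]acetate | COC(=O)C[C@H]1C[C@@H](O[Si](c2ccccc2)(c2ccccc2)C(C)(C)C)C[C@@H](C[C@@H](C)C#C[Si](C(C)C)(C(C)C)C(C)C)O1 | intermediate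
23 | 2-[(2R,4S,6R)-4-(tert-butyldiphenylsilyloxy)-6-[(2R)-2-methyl-4-(triisopropylsilyl)but-3-yn-1-yl]oxan-2-yl]acetaldehyde | O=CC[C@H]1C[C@@H](O[Si](c2ccccc2)(c2ccccc2)C(C)(C)C)C[C@@H](C[C@@H](C)C#C[Si](C(C)C)(C(C)C)C(C)C)O1 | intermediate
24 | dimethyl (4R,5R)-2,2-dimethyl-1,3-dioxolane-4,5-dicarboxylate (from L-tartaric acid) | COC(=O)[C@@H]1OC(C)(C)O[C@H]1C(=O)OC | starting material
25 | lithium enolate of 24 (C24 as in 24; enolate geometry not defined) | [Li]OC(OC)=C1OC(C)(C)O[C@H]1C(=O)OC | intermediate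
26 | aldol adduct: dioxolane diester 24 carrying on C2 (anti to the C24 ester, configured as in 43) the 1-hydroxy-2-(oxan-2-yl)ethyl chain of 23; C3 epimers, C3 left undefined | OC(C[C@H]1C[C@@H](O[Si](c3ccccc3)(c3ccccc3)C(C)(C)C)C[C@@H](C[C@@H](C)C#C[Si](C(C)C)(C(C)C)C(C)C)O1)[C@]2(C(=O)OC)OC(C)(C)O[C@H]2C(=O)OC | intermediate
27 | C3 ketone of 26 (β-keto ester) | O=C(C[C@H]1C[C@@H](O[Si](c3ccccc3)(c3ccccc3)C(C)(C)C)C[C@@H](C[C@@H](C)C#C[Si](C(C)C)(C(C)C)C(C)C)O1)[C@]2(C(=O)OC)OC(C)(C)O[C@H]2C(=O)OC | intermediate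
28 | (3R)-alcohol (C2, C3, C5, C7, C9, C11, C24 as in 43) | O[C@H](C[C@H]1C[C@@H](O[Si](c3ccccc3)(c3ccccc3)C(C)(C)C)C[C@@H](C[C@@H](C)C#C[Si](C(C)C)(C(C)C)C(C)C)O1)[C@]2(C(=O)OC)OC(C)(C)O[C@H]2C(=O)OC | intermediate
29 | C3 triethylsilyl ether of 28 | CC[Si](CC)(CC)O[C@H](C[C@H]1C[C@@H](O[Si](c3ccccc3)(c3ccccc3)C(C)(C)C)C[C@@H](C[C@@H](C)C#C[Si](C(C)C)(C(C)C)C(C)C)O1)[C@]2(C(=O)OC)OC(C)(C)O[C@H]2C(=O)OC | intermediate
30 | C23 N-methoxy-N-methylamide of 29 (C1 methyl ester kept) | CC[Si](CC)(CC)O[C@H](C[C@H]1C[C@@H](O[Si](c3ccccc3)(c3ccccc3)C(C)(C)C)C[C@@H](C[C@@H](C)C#C[Si](C(C)C)(C(C)C)C(C)C)O1)[C@]2(C(=O)OC)OC(C)(C)O[C@H]2C(=O)N(C)OC | intermediate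
31 | C23 methyl ketone (C22 = CH3) | CC[Si](CC)(CC)O[C@H](C[C@H]1C[C@@H](O[Si](c3ccccc3)(c3ccccc3)C(C)(C)C)C[C@@H](C[C@@H](C)C#C[Si](C(C)C)(C(C)C)C(C)C)O1)[C@]2(C(=O)OC)OC(C)(C)O[C@H]2C(C)=O | intermediate
32 | C22–C23 trimethylsilyl enol ether of 31 | CC[Si](CC)(CC)O[C@H](C[C@H]1C[C@@H](O[Si](c3ccccc3)(c3ccccc3)C(C)(C)C)C[C@@H](C[C@@H](C)C#C[Si](C(C)C)(C(C)C)C(C)C)O1)[C@]2(C(=O)OC)OC(C)(C)O[C@H]2C(=C)O[Si](C)(C)C | intermediate
33 | β-hydroxy ketone from 32 and 15 (C21 OH syn to the C20 oxygen, C23 ketone; other centres as in 43) | CC(C)[Si](C#CC[C@H]1O[C@H](C[C@H]1C)[C@H](O)CC(=O)[C@@H]2OC(C)(C)O[C@@]2(C(=O)OC)[C@H](O[Si](CC)(CC)CC)C[C@H]3C[C@@H](O[Si](c4ccccc4)(c4ccccc4)C(C)(C)C)C[C@@H](C[C@@H](C)C#C[Si](C(C)C)(C(C)C)C(C)C)O3)(C(C)C)C(C)C | intermediate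
34 | 21,23-anti diol of 33 | CC(C)[Si](C#CC[C@H]1O[C@H](C[C@H]1C)[C@H](O)C[C@@H](O)[C@@H]2OC(C)(C)O[C@@]2(C(=O)OC)[C@H](O[Si](CC)(CC)CC)C[C@H]3C[C@@H](O[Si](c4ccccc4)(c4ccccc4)C(C)(C)C)C[C@@H](C[C@@H](C)C#C[Si](C(C)C)(C(C)C)C(C)C)O3)(C(C)C)C(C)C | intermediate
35 | γ-lactone (C1–O–C23) cis-fused to the 2,24-O-isopropylidene ketal, all-cis at C2/C24/C23, free C21 OH | CC(C)[Si](C#CC[C@H]1O[C@H](C[C@H]1C)[C@H](O)C[C@H]5OC(=O)[C@]6(OC(C)(C)O[C@@H]56)[C@H](O[Si](CC)(CC)CC)C[C@H]3C[C@@H](O[Si](c4ccccc4)(c4ccccc4)C(C)(C)C)C[C@@H](C[C@@H](C)C#C[Si](C(C)C)(C(C)C)C(C)C)O3)(C(C)C)C(C)C | intermediate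
36 | C21 tert-butyldiphenylsilyl ether of 35 | CC(C)[Si](C#CC[C@H]1O[C@H](C[C@H]1C)[C@H](O[Si](c7ccccc7)(c7ccccc7)C(C)(C)C)C[C@H]5OC(=O)[C@]6(OC(C)(C)O[C@@H]56)[C@H](O[Si](CC)(CC)CC)C[C@H]3C[C@@H](O[Si](c4ccccc4)(c4ccccc4)C(C)(C)C)C[C@@H](C[C@@H](C)C#C[Si](C(C)C)(C(C)C)C(C)C)O3)(C(C)C)C(C)C | intermediate
37 | seco 2,3,24-triol (lactone, two TBDPS ethers, two TIPS-alkynes) | CC(C)[Si](C#CC[C@H]1O[C@H](C[C@H]1C)[C@H](O[Si](c7ccccc7)(c7ccccc7)C(C)(C)C)C[C@H]5OC(=O)[C@@](O)([C@H]5O)[C@H](O)C[C@H]3C[C@@H](O[Si](c4ccccc4)(c4ccccc4)C(C)(C)C)C[C@@H](C[C@@H](C)C#C[Si](C(C)C)(C(C)C)C(C)C)O3)(C(C)C)C(C)C | intermediate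
38 | seco 3,24-di-O-butanoate of 37 | CC(C)[Si](C#CC[C@H]1O[C@H](C[C@H]1C)[C@H](O[Si](c7ccccc7)(c7ccccc7)C(C)(C)C)C[C@H]5OC(=O)[C@@](O)([C@H]5OC(=O)CCC)[C@H](OC(=O)CCC)C[C@H]3C[C@@H](O[Si](c4ccccc4)(c4ccccc4)C(C)(C)C)C[C@@H](C[C@@H](C)C#C[Si](C(C)C)(C(C)C)C(C)C)O3)(C(C)C)C(C)C | intermediate
39 | disilver diacetylide of 40 | [Ag]C#CC[C@H]1O[C@H](C[C@H]1C)[C@H](O[Si](c7ccccc7)(c7ccccc7)C(C)(C)C)C[C@H]5OC(=O)[C@@](O)([C@H]5OC(=O)CCC)[C@H](OC(=O)CCC)C[C@H]3C[C@@H](O[Si](c4ccccc4)(c4ccccc4)C(C)(C)C)C[C@@H](C[C@@H](C)C#C[Ag])O3 | intermediate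
40 | seco bis(terminal alkyne) di-O-butanoate | C#CC[C@H]1O[C@H](C[C@H]1C)[C@H](O[Si](c7ccccc7)(c7ccccc7)C(C)(C)C)C[C@H]5OC(=O)[C@@](O)([C@H]5OC(=O)CCC)[C@H](OC(=O)CCC)C[C@H]3C[C@@H](O[Si](c4ccccc4)(c4ccccc4)C(C)(C)C)C[C@@H](C[C@@H](C)C#C)O3 | intermediate
41 | macrocyclic 12,14-diyne (7,21-bis-O-TBDPS, 3,24-di-O-butanoyl) | CCCC(=O)O[C@@H]1C[C@H]2C[C@@H](O[Si](c4ccccc4)(c4ccccc4)C(C)(C)C)C[C@@H](C[C@@H](C)C#CC#CC[C@H]3O[C@H](C[C@H]3C)[C@H](O[Si](c7ccccc7)(c7ccccc7)C(C)(C)C)C[C@H]3OC(=O)[C@@]1(O)[C@H]3OC(=O)CCC)O2 | intermediate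
42 | 7,21-bis-O-TBDPS ether of the target, (12Z,14Z)-diene | CCCC(=O)O[C@@H]1C[C@H]2C[C@@H](O[Si](c4ccccc4)(c4ccccc4)C(C)(C)C)C[C@@H](C[C@@H](C)/C=C\C=C/C[C@H]3O[C@H](C[C@H]3C)[C@H](O[Si](c7ccccc7)(c7ccccc7)C(C)(C)C)C[C@H]3OC(=O)[C@@]1(O)[C@H]3OC(=O)CCC)O2 | intermediate
43 | CNP0255197.1 (2S,3R,5R,7S,9R,11R,12Z,14Z,17R,18R,20R,21R,23R,24S in the atom labels of the overview) | CCCC(=O)O[C@@H]1C[C@H]2C[C@@H](O)C[C@@H](C[C@@H](C)/C=C\C=C/C[C@H]3O[C@H](C[C@H]3C)[C@H](O)C[C@H]3OC(=O)[C@@]1(O)[C@H]3OC(=O)CCC)O2 | target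

**Step count**

Total: 31 steps. Longest linear sequence: 22 steps (steps 10–22, then 23–31, from 16).

**Steps most likely to fail**

Step 4 (key step). What may go wrong: the β-silyloxy group destabilises the oxocarbenium ion, so ionisation may be slow and give way to hydrolytic fragmentation of the acetal, loss of the silyl ether, or erosion of the 2,5-cis selectivity. The fallback makes the same C19–C20 bond as a C19=C20 double bond by ring-closing metathesis of an enol ether. It sets out from 3, which is oxidised (NaClO2, NaH2PO4, 2-methylbut-2-ene) to (tert-butyldimethylsilyloxy)acetic acid F1. Separately, commercial benzyloxyacetaldehyde is crotylated with a (Z)-crotyl-diisopinocampheylborane (antipode chosen for the drawn product) to the syn alcohol (2S,3R)-1-(benzyloxy)-3-methylpent-4-en-2-ol F2, so C17 and C18 are set by reagent control. DCC/DMAP esterification of F2 with F1 gives the silyloxyacetate ester F3, and Tebbe methylenation (Cp2TiCH2AlClMe2) gives the acyclic enol ether F4. Ring-closing metathesis with the second-generation Grubbs catalyst (or a molybdenum alkylidene) then gives the 2,3-dihydrofuran F5. Hydrogenation over Pd/C from the face opposite the cis C17/C18 substituents sets C20 and removes the benzyl group, and the route is rejoined at 9.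

Step 6. What may go wrong: poor facial discrimination in hydrogen delivery to the exocyclic alkene, migration of the alkene into the ring before reduction, or hydrogenolysis of the allylic ring C–O bond. The fallback reduces an endocyclic alkene flanked by both ring substituents instead. It sets out from 7: kinetic enolisation towards C19 (KHMDS, PhNTf2, THF, −78 °C) gives the enol triflate F6. Fe(acac)3-catalysed coupling with MeMgBr gives the 3-methyl-2,5-dihydrofuran F7. Hydrogenation over Rh/Al2O3 (non-hydrogenolytic; both cis substituents shield one face of the flat ring) gives the all-cis benzyl ether F8, and hydrogenolysis (H2, Pd/C) returns to the route at 9.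

Step 29. What may go wrong: intermolecular oxidative coupling to dimers and oligomers may outrun ring closure, or strain may prevent closure of a ring that contains the rigid diyne rod. The fallback builds the diene from two (Z)-vinyl iodides and closes the ring by a zerovalent-nickel reductive coupling, which also makes step 30 unnecessary. It sets out from 40: iodination of both alkyne termini (NIS, AgNO3 cat., acetone) gives the bis(iodoalkyne) F9. cis-Reduction with diimide (2-nitrobenzenesulfonylhydrazide, Et3N) gives the bis[(Z)-vinyl iodide] F10. Intramolecular reductive coupling (Ni(cod)2, PPh3, DMF, high dilution) should form C13–C14 with retention of both alkene geometries and rejoin the route at 42.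

**Further compounds**

F1 | step 4 | (tert-butyldimethylsilyloxy)acetic acid | OC(=O)CO[Si](C)(C)C(C)(C)C
F2 | step 4 | (2S,3R)-1-(benzyloxy)-3-methylpent-4-en-2-ol | c1ccccc1COC[C@@H](O)[C@H](C)C=C
F3 | step 4 | (2S,3R)-1-(benzyloxy)-3-methylpent-4-en-2-yl (tert-butyldimethylsilyloxy)acetate | c1ccccc1COC[C@@H](OC(=O)CO[Si](C)(C)C(C)(C)C)[C@H](C)C=C
F4 | step 4 | acyclic enol ether (methylenated F3) | c1ccccc1COC[C@@H](OC(=C)CO[Si](C)(C)C(C)(C)C)[C@H](C)C=C
F5 | step 4 | (2S,3R)-2-[(benzyloxy)methyl]-5-[(tert-butyldimethylsilyloxy)methyl]-3-methyl-2,3-dihydrofuran | c1ccccc1COC[C@H]2OC(=C[C@H]2C)CO[Si](C)(C)C(C)(C)C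
F6 | step 6 | (2R,5R)-2-[(benzyloxy)methyl]-5-[(tert-butyldimethylsilyloxy)methyl]-2,5-dihydrofuran-3-yl triflate | c1ccccc1COC[C@H]2O[C@H](C=C2OS(=O)(=O)C(F)(F)F)CO[Si](C)(C)C(C)(C)C
F7 | step 6 | (2S,5R)-2-[(benzyloxy)methyl]-5-[(tert-butyldimethylsilyloxy)methyl]-3-methyl-2,5-dihydrofuran | c1ccccc1COC[C@H]2O[C@H](C=C2C)CO[Si](C)(C)C(C)(C)C
F8 | step 6 | (2S,3R,5R)-2-[(benzyloxy)methyl]-5-[(tert-butyldimethylsilyloxy)methyl]-3-methyloxolane (benzyl ether of 9) | c1ccccc1COC[C@H]2O[C@H](C[C@H]2C)CO[Si](C)(C)C(C)(C)C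
F9 | step 29 | bis(iodoalkyne) of 40 | IC#CC[C@H]1O[C@H](C[C@H]1C)[C@H](O[Si](c7ccccc7)(c7ccccc7)C(C)(C)C)C[C@H]5OC(=O)[C@@](O)([C@H]5OC(=O)CCC)[C@H](OC(=O)CCC)C[C@H]3C[C@@H](O[Si](c4ccccc4)(c4ccccc4)C(C)(C)C)C[C@@H](C[C@@H](C)C#CI)O3
F10 | step 29 | bis[(Z)-vinyl iodide] of 40 | I/C=C\C[C@H]1O[C@H](C[C@H]1C)[C@H](O[Si](c7ccccc7)(c7ccccc7)C(C)(C)C)C[C@H]5OC(=O)[C@@](O)([C@H]5OC(=O)CCC)[C@H](OC(=O)CCC)C[C@H]3C[C@@H](O[Si](c4ccccc4)(c4ccccc4)C(C)(C)C)C[C@@H](C[C@@H](C)/C=C\I)O3
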